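**Retrosynthetic overview**

1. Target 38 ⇐ hexabenzyl ether 37 (hydrogenolysis) ⇐ boronate 25 + bromide 36 by Suzuki–Miyaura coupling (the 5–5′ biaryl bond, made last).
2. 25 ⇐ hydroxy lactone 22 (lactone C=O → CH2, then Br → Bpin); 36 ⇐ hydroxy lactone 32 (lactone opened, tetralin ring closed by quinone-methide Friedel–Crafts alkylation).
3. 22 / 32 ⇐ lactones 15 / 13 by enolate benzylation, then enolate hydroxylation (quaternary carbinol; both attacks anti to the C4 substituent); 15 ⇐ 13 by exchange of the phenol MOM group for benzyl.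
4. 13 ⇐ imide 6 + aldehyde 2 by one Evans syn-aldol addition with lactonisation (key C–C bond; sets the benzylic carbinol carbon and its neighbour for both halves).
5. Ring order: the γ-lactone is formed first and is common to both halves; it becomes the tetrahydrofuran ring (series A) or is opened and replaced by the tetralin carbocycle (series B); the biaryl bond joins the two ring systems at the end.

Assumption: the structure is taken exactly as written (tetrahydrofuran unit 3S,4R,5S with a 3-hydroxy-4-methoxybenzyl group; tetralin unit 1S,2S,3S counted from the aryl-bearing carbon).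

**Common part (one aldol for both halves)**

Step 1
Reactants: 1 5-bromovanillin (3-bromo-4-hydroxy-5-methoxybenzaldehyde)
Product: 2 3-bromo-5-methoxy-4-(methoxymethoxy)benzaldehyde
Conditions: MOMCl, iPr2NEt, CH2Cl2, 0 °C → rt
Reagents that add atoms: chloromethyl methyl ether, COCCl
Why: O-alkylation of the phenol to the methoxymethyl acetal, chosen because acid removes it when the free para-phenol is needed for ring closure (step 21) and allows its exchange for benzyl in series A (steps 7 and 8).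

Step 2
Reactants: 3 (S)-4-benzyl-1,3-oxazolidin-2-one; 4 methyl 4-chloro-4-oxobutanoate
Product: 6 methyl 4-[(4S)-4-benzyl-2-oxo-1,3-oxazolidin-3-yl]-4-oxobutanoate, via N-lithio oxazolidinone 5 (not isolated)
Conditions: n-BuLi, THF, −78 °C; then 4, −78 → 0 °C
Reagents that add atoms: none
Why: N-acylation of the lithiated auxiliary by the acid chloride (nucleophilic acyl substitution), the methyl ester being far less electrophilic; the auxiliary stereocentre is untouched.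

Step 3
Reactants: 6 methyl 4-[(4S)-4-benzyl-2-oxo-1,3-oxazolidin-3-yl]-4-oxobutanoate; 2 3-bromo-5-methoxy-4-(methoxymethoxy)benzaldehyde
Product: 9 (4S)-4-benzyl-3-{[(2S,3S)-2-[3-bromo-5-methoxy-4-(methoxymethoxy)phenyl]-5-oxooxolan-3-yl]carbonyl}-1,3-oxazolidin-2-one, via boron enolate 7 (not isolated), via syn-aldol adduct 8 (not isolated)
Conditions: Bu2BOTf, iPr2NEt, CH2Cl2, 0 °C; 2, −78 → 0 °C; pH 7 buffer/MeOH/H2O2 (30%), 0 °C; then pyridinium p-toluenesulfonate (cat.), CH2Cl2, rt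
Reagents that add atoms: none
Why: Evans syn-aldol addition in which the Z-dibutylboron enolate reacts through a closed Zimmerman–Traxler transition state on the face away from the auxiliary benzyl group, giving the (S,S) syn adduct whose hydroxyl then lactonises onto the methyl ester to the 2,3-trans lactone without touching either new centre.

Step 4
Reactants: 9 (4S)-4-benzyl-3-{[(2S,3S)-2-[3-bromo-5-methoxy-4-(methoxymethoxy)phenyl]-5-oxooxolan-3-yl]carbonyl}-1,3-oxazolidin-2-one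
Product: 11 (2S,3S)-2-[3-bromo-5-methoxy-4-(methoxymethoxy)phenyl]-5-oxooxolane-3-carboxylic acid, via peroxy acid 10 (not isolated)
Conditions: LiOH, H2O2 (30%), THF/H2O (3:1), 0 °C; aq. Na2SO3; then 1 M HCl (0 °C, brief)
Reagents that add atoms: hydrogen peroxide, OO
Why: Hydroperoxide anion attacks the exocyclic imide carbonyl selectively (LiOOH auxiliary cleavage), sulfite reduces the peracid, and the lactone acid is recovered on short cold acidification, which the MOM acetal survives, without epimerisation.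

Step 5
Reactants: 11 (2S,3S)-2-[3-bromo-5-methoxy-4-(methoxymethoxy)phenyl]-5-oxooxolane-3-carboxylic acid
Product: 12 (4R,5S)-5-[3-bromo-5-methoxy-4-(methoxymethoxy)phenyl]-4-(hydroxymethyl)oxolan-2-one
Conditions: BH3·SMe2, THF, 0 °C → rt; MeOH quench
Reagents that add atoms: none
Why: Borane reduces the free carboxylic acid much faster than the lactone (chemoselective reduction via the acyloxyborane), leaving both stereocentres, the MOM acetal and the aryl bromide intact.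

Step 6
Reactants: 12 (4R,5S)-5-[3-bromo-5-methoxy-4-(methoxymethoxy)phenyl]-4-(hydroxymethyl)oxolan-2-one
Product: 13 (4R,5S)-4-[(benzyloxy)methyl]-5-[3-bromo-5-methoxy-4-(methoxymethoxy)phenyl]oxolan-2-one
Conditions: 2-benzyloxy-1-methylpyridinium triflate, MgO, PhCF3, 83 °C
Reagents that add atoms: 2-benzyloxy-1-methylpyridinium trifluoromethanesulfonate, C[n+]1ccccc1OCc1ccccc1.[O-]S(=O)(=O)C(F)(F)F
Why: Dudley benzylation transfers a benzyl cation to the primary alcohol under essentially neutral conditions, so the base-sensitive hydroxymethyl lactone neither translactonises nor epimerises and the MOM acetal is unaffected.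

**Series A (tetrahydrofuran half)**

Step 7
Reactants: 13 (4R,5S)-4-[(benzyloxy)methyl]-5-[3-bromo-5-methoxy-4-(methoxymethoxy)phenyl]oxolan-2-one
Product: 14 (4R,5S)-4-[(benzyloxy)methyl]-5-(3-bromo-4-hydroxy-5-methoxyphenyl)oxolan-2-one
Conditions: CF3CO2H/CH2Cl2/H2O (20:80:1), 0 °C → rt; aqueous work-up
Reagents that add atoms: none
Why: Acid-catalysed acetal hydrolysis of the aryl MOM ether leaves the alkyl benzyl ether and the lactone alone, and any reversible ionisation of the benzylic lactone C–O bond can only re-close to the same, thermodynamically favoured 4,5-trans lactone.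

Step 8
Reactants: 14 (4R,5S)-4-[(benzyloxy)methyl]-5-(3-bromo-4-hydroxy-5-methoxyphenyl)oxolan-2-one
Product: 15 (4R,5S)-5-[4-(benzyloxy)-3-bromo-5-methoxyphenyl]-4-[(benzyloxy)methyl]oxolan-2-one
Conditions: BnBr, K2CO3, DMF, 0 °C → rt
Reagents that add atoms: benzyl bromide, BrCc1ccccc1
Why: Williamson etherification of the acidic phenoxide with a reactive benzylic bromide at low temperature, which is faster than any ring opening of the lactone and touches no stereocentre.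

Step 9
Reactants: 16 3-(benzyloxy)-4-methoxybenzaldehyde
Product: 17 [3-(benzyloxy)-4-methoxyphenyl]methanol
Conditions: NaBH4, MeOH, 0 °C
Reagents that add atoms: none
Why: Simple hydride reduction of an aromatic aldehyde to the benzylic alcohol.

Step 10
Reactants: 17 [3-(benzyloxy)-4-methoxyphenyl]methanol
Product: 18 2-(benzyloxy)-4-(bromomethyl)-1-methoxybenzene
Conditions: PBr3, Et2O, 0 °C
Reagents that add atoms: phosphorus tribromide, BrP(Br)Br
Why: The benzylic alcohol is converted through its phosphite into the bromide by SN2 displacement; the product is used at once.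

Step 11
Reactants: 15 (4R,5S)-5-[4-(benzyloxy)-3-bromo-5-methoxyphenyl]-4-[(benzyloxy)methyl]oxolan-2-one; 18 2-(benzyloxy)-4-(bromomethyl)-1-methoxybenzene
Product: 20 (3S,4R,5S)-5-[4-(benzyloxy)-3-bromo-5-methoxyphenyl]-3-[3-(benzyloxy)-4-methoxybenzyl]-4-[(benzyloxy)methyl]oxolan-2-one, via lithium enolate 19 (not isolated)
Conditions: LiN(SiMe3)2, THF, −78 °C; then 18, −78 → −40 °C
Reagents that add atoms: none
Why: SN2 alkylation of the lactone enolate by the reactive benzylic bromide occurs on the face opposite the adjacent C4 benzyloxymethyl group, giving the 3,4-trans lactone (3S).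

Step 12
Reactants: 20 (3S,4R,5S)-5-[4-(benzyloxy)-3-bromo-5-methoxyphenyl]-3-[3-(benzyloxy)-4-methoxybenzyl]-4-[(benzyloxy)methyl]oxolan-2-one
Product: 22 (3S,4R,5S)-5-[4-(benzyloxy)-3-bromo-5-methoxyphenyl]-3-[3-(benzyloxy)-4-methoxybenzyl]-4-[(benzyloxy)methyl]-3-hydroxyoxolan-2-one, via potassium enolate 21 (not isolated)
Conditions: KN(SiMe3)2, THF, −78 °C; Davis oxaziridine, −78 °C; AcOH quench
Reagents that add atoms: 3-phenyl-2-(phenylsulfonyl)oxaziridine (Davis oxaziridine), O=S(=O)(c1ccccc1)N1OC1c1ccccc1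
Why: Davis enolate hydroxylation, in which the planar enolate again takes the electrophile anti to the C4 substituent, so the new hydroxyl ends trans and the benzyl group cis to C4 (3S quaternary carbinol).

Step 13
Reactants: 22 (3S,4R,5S)-5-[4-(benzyloxy)-3-bromo-5-methoxyphenyl]-3-[3-(benzyloxy)-4-methoxybenzyl]-4-[(benzyloxy)methyl]-3-hydroxyoxolan-2-one
Product: 23 (3S,4R,5S)-5-[4-(benzyloxy)-3-bromo-5-methoxyphenyl]-3-[3-(benzyloxy)-4-methoxybenzyl]-4-[(benzyloxy)methyl]oxolane-2,3-diol (lactol, both anomers)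
Conditions: iBu2AlH (2.5 equiv), CH2Cl2, −78 °C; aq. potassium sodium tartrate
Reagents that add atoms: none
Why: Partial hydride reduction of the lactone stops at the aluminium hemiacetal at −78 °C and gives the lactol on work-up, with the benzylic ring C–O bond and all stereocentres retained.

Step 14
Reactants: 23 (3S,4R,5S)-5-[4-(benzyloxy)-3-bromo-5-methoxyphenyl]-3-[3-(benzyloxy)-4-methoxybenzyl]-4-[(benzyloxy)methyl]oxolane-2,3-diol
Product: 24 (3S,4R,5S)-5-[4-(benzyloxy)-3-bromo-5-methoxyphenyl]-3-[3-(benzyloxy)-4-methoxybenzyl]-4-[(benzyloxy)methyl]oxolan-3-ol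
Conditions: Et3SiH, BF3·OEt2, CH2Cl2, −78 → −20 °C
Reagents that add atoms: none
Why: Ionic hydrogenation of the lactol, in which BF3 generates the cyclic oxocarbenium ion and Et3SiH reduces it to CH2, while the benzylic ring C–O bond sits on an aryl ring that is a poor cation stabiliser (benzyloxy group flanked by bromine and methoxy) and does not ionise; no stereocentre changes.

Step 15
Reactants: 24 (3S,4R,5S)-5-[4-(benzyloxy)-3-bromo-5-methoxyphenyl]-3-[3-(benzyloxy)-4-methoxybenzyl]-4-[(benzyloxy)methyl]oxolan-3-ol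
Product: 25 (3S,4R,5S)-5-[4-(benzyloxy)-3-methoxy-5-(4,4,5,5-tetramethyl-1,3,2-dioxaborolan-2-yl)phenyl]-3-[3-(benzyloxy)-4-methoxybenzyl]-4-[(benzyloxy)methyl]oxolan-3-ol
Conditions: B2pin2, Pd(dppf)Cl2·CH2Cl2 (5 mol%), KOAc, 1,4-dioxane, 90 °C
Reagents that add atoms: bis(pinacolato)diboron, CC1(C)OB(OC1(C)C)B1OC(C)(C)C(C)(C)O1
Why: Miyaura borylation of the aryl bromide under weakly basic acetate conditions, which the single tertiary alcohol and the benzyl ethers tolerate.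

**Series B (tetralin half)**

Step 16
Reactants: 26 4-(benzyloxy)-3-methoxybenzaldehyde
Product: 27 [4-(benzyloxy)-3-methoxyphenyl]methanol
Conditions: NaBH4, MeOH, 0 °C
Reagents that add atoms: none
Why: Hydride reduction of the aromatic aldehyde.

Step 17
Reactants: 27 [4-(benzyloxy)-3-methoxyphenyl]methanol
Product: 28 1-(benzyloxy)-4-(bromomethyl)-2-methoxybenzene
Conditions: PBr3, Et2O, 0 °C
Reagents that add atoms: phosphorus tribromide, BrP(Br)Br
Why: SN2 bromination of the benzylic alcohol via its phosphite; the bromide is used at once.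

Step 18
Reactants: 13 (4R,5S)-4-[(benzyloxy)methyl]-5-[3-bromo-5-methoxy-4-(methoxymethoxy)phenyl]oxolan-2-one; 28 1-(benzyloxy)-4-(bromomethyl)-2-methoxybenzene
Product: 30 (3S,4R,5S)-3-[4-(benzyloxy)-3-methoxybenzyl]-4-[(benzyloxy)methyl]-5-[3-bromo-5-methoxy-4-(methoxymethoxy)phenyl]oxolan-2-one, via lithium enolate 29 (not isolated)
Conditions: LiN(SiMe3)2, THF, −78 °C; then 28, −78 → −40 °C
Reagents that add atoms: none
Why: Enolate alkylation (SN2) trans to the C4 substituent, as in step 11, giving the 3S centre.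

Step 19
Reactants: 30 (3S,4R,5S)-3-[4-(benzyloxy)-3-methoxybenzyl]-4-[(benzyloxy)methyl]-5-[3-bromo-5-methoxy-4-(methoxymethoxy)phenyl]oxolan-2-one
Product: 32 (3S,4R,5S)-3-[4-(benzyloxy)-3-methoxybenzyl]-4-[(benzyloxy)methyl]-5-[3-bromo-5-methoxy-4-(methoxymethoxy)phenyl]-3-hydroxyoxolan-2-one, via potassium enolate 31 (not isolated)
Conditions: KN(SiMe3)2, THF, −78 °C; Davis oxaziridine, −78 °C; AcOH quench
Reagents that add atoms: 3-phenyl-2-(phenylsulfonyl)oxaziridine (Davis oxaziridine), O=S(=O)(c1ccccc1)N1OC1c1ccccc1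
Why: Davis enolate hydroxylation anti to the C4 substituent, as in step 12, setting the 3S quaternary carbinol.

Step 20
Reactants: 32 (3S,4R,5S)-3-[4-(benzyloxy)-3-methoxybenzyl]-4-[(benzyloxy)methyl]-5-[3-bromo-5-methoxy-4-(methoxymethoxy)phenyl]-3-hydroxyoxolan-2-one
Product: 33 (1S,2R,3S)-3-[4-(benzyloxy)-3-methoxybenzyl]-2-[(benzyloxy)methyl]-1-[3-bromo-5-methoxy-4-(methoxymethoxy)phenyl]butane-1,3,4-triol
Conditions: LiBH4, THF, 0 °C → rt; aq. NH4Cl
Reagents that add atoms: none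
Why: Hydride reduction of the lactone to the 1,4-diol, which leaves the aryl bromide, the MOM acetal, the benzyl ethers and all stereocentres untouched.

Step 21
Reactants: 33 (1S,2R,3S)-3-[4-(benzyloxy)-3-methoxybenzyl]-2-[(benzyloxy)methyl]-1-[3-bromo-5-methoxy-4-(methoxymethoxy)phenyl]butane-1,3,4-triol
Product: 35 (1S,2S,3S)-7-(benzyloxy)-2-[(benzyloxy)methyl]-1-(3-bromo-4-hydroxy-5-methoxyphenyl)-3-(hydroxymethyl)-6-methoxy-1,2,3,4-tetrahydronaphthalen-3-ol, via phenol triol 34 (not isolated)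
Conditions: HCl (1.25 M in MeOH), 45 °C
Reagents that add atoms: none
Why: Acid removes the MOM acetal, the freed para-hydroxybenzylic alcohol ionises to a protonated quinone methide, and the electron-rich benzyl ring closes the six-membered ring para to its methoxy group (intramolecular Friedel–Crafts alkylation of the olivil-to-cycloolivil type), with the new C1 aryl group trans to the C2 substituent (1S) as the pseudo-equatorial, thermodynamically favoured isomer.

Step 22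
Reactants: 35 (1S,2S,3S)-7-(benzyloxy)-2-[(benzyloxy)methyl]-1-(3-bromo-4-hydroxy-5-methoxyphenyl)-3-(hydroxymethyl)-6-methoxy-1,2,3,4-tetrahydronaphthalen-3-ol
Product: 36 (1S,2S,3S)-7-(benzyloxy)-1-[4-(benzyloxy)-3-bromo-5-methoxyphenyl]-2-[(benzyloxy)methyl]-3-(hydroxymethyl)-6-methoxy-1,2,3,4-tetrahydronaphthalen-3-ol
Conditions: BnBr, K2CO3, DMF, rt
Reagents that add atoms: benzyl bromide, BrCc1ccccc1
Why: Williamson etherification that is selective for the acidic phenol over the aliphatic alcohols with carbonate as base.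

**Union and deprotection**

Step 23
Reactants: 25 (3S,4R,5S)-5-[4-(benzyloxy)-3-methoxy-5-(4,4,5,5-tetramethyl-1,3,2-dioxaborolan-2-yl)phenyl]-3-[3-(benzyloxy)-4-methoxybenzyl]-4-[(benzyloxy)methyl]oxolan-3-ol; 36 (1S,2S,3S)-7-(benzyloxy)-1-[4-(benzyloxy)-3-bromo-5-methoxyphenyl]-2-[(benzyloxy)methyl]-3-(hydroxymethyl)-6-methoxy-1,2,3,4-tetrahydronaphthalen-3-ol
Product: 37 (3S,4R,5S)-5-{4-(benzyloxy)-3-[2-(benzyloxy)-5-[(1S,2S,3S)-7-(benzyloxy)-2-[(benzyloxy)methyl]-3-hydroxy-3-(hydroxymethyl)-6-methoxy-1,2,3,4-tetrahydronaphthalen-1-yl]-3-methoxyphenyl]-5-methoxyphenyl}-3-[3-(benzyloxy)-4-methoxybenzyl]-4-[(benzyloxy)methyl]oxolan-3-ol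
Conditions: Pd(OAc)2 (5 mol%), 2-dicyclohexylphosphino-2′,6′-dimethoxybiphenyl (SPhos, 10 mol%), K3PO4, PhMe/H2O (10:1), 90 °C
Reagents that add atoms: none
Why: Suzuki–Miyaura cross-coupling with a bulky electron-rich biarylphosphine that handles the two ortho-benzyloxy partners and tolerates free alcohols; no stereocentre is involved.

Step 24
Reactants: 37 hexabenzyl ether (full name as in step 23)
Product: 38 (3S,4R,5S)-5-{4-hydroxy-3-[2-hydroxy-5-[(1S,2S,3S)-3,7-dihydroxy-2,3-bis(hydroxymethyl)-6-methoxy-1,2,3,4-tetrahydronaphthalen-1-yl]-3-methoxyphenyl]-5-methoxyphenyl}-3-(3-hydroxy-4-methoxybenzyl)-4-(hydroxymethyl)oxolan-3-ol (CNP0252244.1)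
Conditions: H2 (1 atm), 10% Pd/C, THF/MeOH (1:1), rt, stopped at full debenzylation
Reagents that add atoms: none
Why: Catalytic hydrogenolysis cleaves the four aryl and two alkyl benzyl ethers under neutral conditions, which leave the cyclic benzylic ether of the tetrahydrofuran and all six stereocentres intact.

**Compound list**

1 | 5-bromovanillin (3-bromo-4-hydroxy-5-methoxybenzaldehyde) | O=Cc1cc(OC)c(O)c(Br)c1 | starting material
2 | 3-bromo-5-methoxy-4-(methoxymethoxy)benzaldehyde | O=Cc1cc(OC)c(OCOC)c(Br)c1 | intermediate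
3 | (S)-4-benzyl-1,3-oxazolidin-2-one | O=C1OC[C@H](Cc2ccccc2)N1 | starting material
4 | methyl 4-chloro-4-oxobutanoate | COC(=O)CCC(Cl)=O | starting material
5 | lithium (S)-4-benzyl-2-oxo-1,3-oxazolidin-3-ide | [Li+].O=C1OC[C@H](Cc2ccccc2)[N-]1 | intermediate (not isolated)
6 | methyl 4-[(4S)-4-benzyl-2-oxo-1,3-oxazolidin-3-yl]-4-oxobutanoate | COC(=O)CCC(=O)N1C(=O)OC[C@@H]1Cc1ccccc1 | intermediate
7 | (Z)-O-dibutylboryl enolate of 6 | COC(=O)C/C=C(\OB(CCCC)CCCC)N1C(=O)OC[C@@H]1Cc1ccccc1 | intermediate (not isolated)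
8 | methyl (3S)-3-{(S)-[3-bromo-5-methoxy-4-(methoxymethoxy)phenyl](hydroxy)methyl}-4-[(4S)-4-benzyl-2-oxo-1,3-oxazolidin-3-yl]-4-oxobutanoate | COC(=O)C[C@@H]([C@H](O)c1cc(OC)c(OCOC)c(Br)c1)C(=O)N1C(=O)OC[C@@H]1Cc1ccccc1 | intermediate (not isolated)
9 | (4S)-4-benzyl-3-{[(2S,3S)-2-[3-bromo-5-methoxy-4-(methoxymethoxy)phenyl]-5-oxooxolan-3-yl]carbonyl}-1,3-oxazolidin-2-one | C1C(=O)O[C@H](c2cc(OC)c(OCOC)c(Br)c2)[C@H]1C(=O)N1C(=O)OC[C@@H]1Cc1ccccc1 | intermediate
10 | (2S,3S)-2-[3-bromo-5-methoxy-4-(methoxymethoxy)phenyl]-5-oxooxolane-3-carboperoxoic acid | C1C(=O)O[C@H](c2cc(OC)c(OCOC)c(Br)c2)[C@H]1C(=O)OO | intermediate (not isolated)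
11 | (2S,3S)-2-[3-bromo-5-methoxy-4-(methoxymethoxy)phenyl]-5-oxooxolane-3-carboxylic acid | C1C(=O)O[C@H](c2cc(OC)c(OCOC)c(Br)c2)[C@H]1C(=O)O | intermediate
12 | (4R,5S)-5-[3-bromo-5-methoxy-4-(methoxymethoxy)phenyl]-4-(hydroxymethyl)oxolan-2-one | C1C(=O)O[C@H](c2cc(OC)c(OCOC)c(Br)c2)[C@H]1CO | intermediate
13 | (4R,5S)-4-[(benzyloxy)methyl]-5-[3-bromo-5-methoxy-4-(methoxymethoxy)phenyl]oxolan-2-one | C1C(=O)O[C@H](c2cc(OC)c(OCOC)c(Br)c2)[C@H]1COCc1ccccc1 | intermediate
14 | (4R,5S)-4-[(benzyloxy)methyl]-5-(3-bromo-4-hydroxy-5-methoxyphenyl)oxolan-2-one | C1C(=O)O[C@H](c2cc(OC)c(O)c(Br)c2)[C@H]1COCc1ccccc1 | intermediate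
15 | (4R,5S)-5-[4-(benzyloxy)-3-bromo-5-methoxyphenyl]-4-[(benzyloxy)methyl]oxolan-2-one | C1C(=O)O[C@H](c2cc(OC)c(OCc3ccccc3)c(Br)c2)[C@H]1COCc1ccccc1 | intermediate
16 | 3-(benzyloxy)-4-methoxybenzaldehyde | O=Cc1ccc(OC)c(OCc2ccccc2)c1 | starting material
17 | [3-(benzyloxy)-4-methoxyphenyl]methanol | OCc1ccc(OC)c(OCc2ccccc2)c1 | intermediate
18 | 2-(benzyloxy)-4-(bromomethyl)-1-methoxybenzene | BrCc1ccc(OC)c(OCc2ccccc2)c1 | intermediate
19 | lithium enolate of 15 | [Li+].C1=C([O-])O[C@H](c2cc(OC)c(OCc3ccccc3)c(Br)c2)[C@H]1COCc1ccccc1 | intermediate (not isolated)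
20 | (3S,4R,5S)-5-[4-(benzyloxy)-3-bromo-5-methoxyphenyl]-3-[3-(benzyloxy)-4-methoxybenzyl]-4-[(benzyloxy)methyl]oxolan-2-one | COc1ccc(C[C@@H]2C(=O)O[C@H](c3cc(OC)c(OCc4ccccc4)c(Br)c3)[C@H]2COCc2ccccc2)cc1OCc1ccccc1 | intermediate
21 | potassium enolate of 20 | [K+].COc1ccc(CC2=C([O-])O[C@H](c3cc(OC)c(OCc4ccccc4)c(Br)c3)[C@H]2COCc2ccccc2)cc1OCc1ccccc1 | intermediate (not isolated)
22 | (3S,4R,5S)-5-[4-(benzyloxy)-3-bromo-5-methoxyphenyl]-3-[3-(benzyloxy)-4-methoxybenzyl]-4-[(benzyloxy)methyl]-3-hydroxyoxolan-2-one | COc1ccc(C[C@@]2(O)C(=O)O[C@H](c3cc(OC)c(OCc4ccccc4)c(Br)c3)[C@H]2COCc2ccccc2)cc1OCc1ccccc1 | intermediate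
23 | (3S,4R,5S)-5-[4-(benzyloxy)-3-bromo-5-methoxyphenyl]-3-[3-(benzyloxy)-4-methoxybenzyl]-4-[(benzyloxy)methyl]oxolane-2,3-diol (both anomers at C2) | COc1ccc(C[C@@]2(O)C(O)O[C@H](c3cc(OC)c(OCc4ccccc4)c(Br)c3)[C@H]2COCc2ccccc2)cc1OCc1ccccc1 | intermediate
24 | (3S,4R,5S)-5-[4-(benzyloxy)-3-bromo-5-methoxyphenyl]-3-[3-(benzyloxy)-4-methoxybenzyl]-4-[(benzyloxy)methyl]oxolan-3-ol | COc1ccc(C[C@@]2(O)CO[C@H](c3cc(OC)c(OCc4ccccc4)c(Br)c3)[C@H]2COCc2ccccc2)cc1OCc1ccccc1 | intermediate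
25 | (3S,4R,5S)-5-[4-(benzyloxy)-3-methoxy-5-(4,4,5,5-tetramethyl-1,3,2-dioxaborolan-2-yl)phenyl]-3-[3-(benzyloxy)-4-methoxybenzyl]-4-[(benzyloxy)methyl]oxolan-3-ol | COc1ccc(C[C@@]2(O)CO[C@H](c3cc(OC)c(OCc4ccccc4)c(B4OC(C)(C)C(C)(C)O4)c3)[C@H]2COCc2ccccc2)cc1OCc1ccccc1 | intermediate
26 | 4-(benzyloxy)-3-methoxybenzaldehyde | O=Cc1ccc(OCc2ccccc2)c(OC)c1 | starting material
27 | [4-(benzyloxy)-3-methoxyphenyl]methanol | OCc1ccc(OCc2ccccc2)c(OC)c1 | intermediate
28 | 1-(benzyloxy)-4-(bromomethyl)-2-methoxybenzene | BrCc1ccc(OCc2ccccc2)c(OC)c1 | intermediate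
29 | lithium enolate of 13 | [Li+].C1=C([O-])O[C@H](c2cc(OC)c(OCOC)c(Br)c2)[C@H]1COCc1ccccc1 | intermediate (not isolated)
30 | (3S,4R,5S)-3-[4-(benzyloxy)-3-methoxybenzyl]-4-[(benzyloxy)methyl]-5-[3-bromo-5-methoxy-4-(methoxymethoxy)phenyl]oxolan-2-one | COc1cc(C[C@@H]2C(=O)O[C@H](c3cc(OC)c(OCOC)c(Br)c3)[C@H]2COCc2ccccc2)ccc1OCc1ccccc1 | intermediate
31 | potassium enolate of 30 | [K+].COc1cc(CC2=C([O-])O[C@H](c3cc(OC)c(OCOC)c(Br)c3)[C@H]2COCc2ccccc2)ccc1OCc1ccccc1 | intermediate (not isolated)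
32 | (3S,4R,5S)-3-[4-(benzyloxy)-3-methoxybenzyl]-4-[(benzyloxy)methyl]-5-[3-bromo-5-methoxy-4-(methoxymethoxy)phenyl]-3-hydroxyoxolan-2-one | COc1cc(C[C@@]2(O)C(=O)O[C@H](c3cc(OC)c(OCOC)c(Br)c3)[C@H]2COCc2ccccc2)ccc1OCc1ccccc1 | intermediate
33 | (1S,2R,3S)-3-[4-(benzyloxy)-3-methoxybenzyl]-2-[(benzyloxy)methyl]-1-[3-bromo-5-methoxy-4-(methoxymethoxy)phenyl]butane-1,3,4-triol | COc1cc(C[C@@](O)(CO)[C@H](COCc2ccccc2)[C@H](O)c2cc(OC)c(OCOC)c(Br)c2)ccc1OCc1ccccc1 | intermediate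
34 | (1S,2R,3S)-3-[4-(benzyloxy)-3-methoxybenzyl]-2-[(benzyloxy)methyl]-1-(3-bromo-4-hydroxy-5-methoxyphenyl)butane-1,3,4-triol | COc1cc(C[C@@](O)(CO)[C@H](COCc2ccccc2)[C@H](O)c2cc(OC)c(O)c(Br)c2)ccc1OCc1ccccc1 | intermediate (not isolated)
35 | (1S,2S,3S)-7-(benzyloxy)-2-[(benzyloxy)methyl]-1-(3-bromo-4-hydroxy-5-methoxyphenyl)-3-(hydroxymethyl)-6-methoxy-1,2,3,4-tetrahydronaphthalen-3-ol (ring numbered from the aryl-bearing carbon) | Brc1cc([C@H]2c3cc(OCc4ccccc4)c(OC)cc3C[C@@](O)(CO)[C@@H]2COCc2ccccc2)cc(OC)c1O | intermediate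
36 | (1S,2S,3S)-7-(benzyloxy)-1-[4-(benzyloxy)-3-bromo-5-methoxyphenyl]-2-[(benzyloxy)methyl]-3-(hydroxymethyl)-6-methoxy-1,2,3,4-tetrahydronaphthalen-3-ol (ring numbered from the aryl-bearing carbon) | Brc1cc([C@H]2c3cc(OCc4ccccc4)c(OC)cc3C[C@@](O)(CO)[C@@H]2COCc2ccccc2)cc(OC)c1OCc1ccccc1 | intermediate
37 | (3S,4R,5S)-5-{4-(benzyloxy)-3-[2-(benzyloxy)-5-[(1S,2S,3S)-7-(benzyloxy)-2-[(benzyloxy)methyl]-3-hydroxy-3-(hydroxymethyl)-6-methoxy-1,2,3,4-tetrahydronaphthalen-1-yl]-3-methoxyphenyl]-5-methoxyphenyl}-3-[3-(benzyloxy)-4-methoxybenzyl]-4-[(benzyloxy)methyl]oxolan-3-ol | COc1ccc(C[C@@]2(O)CO[C@H](c3cc(OC)c(OCc4ccccc4)c(-c4cc([C@H]5c6cc(OCc7ccccc7)c(OC)cc6C[C@@](O)(CO)[C@@H]5COCc5ccccc5)cc(OC)c4OCc4ccccc4)c3)[C@H]2COCc2ccccc2)cc1OCc1ccccc1 | intermediate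
38 | (3S,4R,5S)-5-{4-hydroxy-3-[2-hydroxy-5-[(1S,2S,3S)-3,7-dihydroxy-2,3-bis(hydroxymethyl)-6-methoxy-1,2,3,4-tetrahydronaphthalen-1-yl]-3-methoxyphenyl]-5-methoxyphenyl}-3-(3-hydroxy-4-methoxybenzyl)-4-(hydroxymethyl)oxolan-3-ol (CNP0252244.1) | COc1ccc(C[C@@]2(O)CO[C@H](c3cc(OC)c(O)c(-c4cc([C@H]5c6cc(O)c(OC)cc6C[C@@](O)(CO)[C@@H]5CO)cc(OC)c4O)c3)[C@H]2CO)cc1O | target

**Totals and risks**

Total step count: 24.
Longest linear sequence: 14 steps (steps 1, 3, 4, 5, 6, 7, 8, 11, 12, 13, 14, 15, 23, 24; the tetralin branch, steps 1, 3–6 and 18–24, has 12).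

The three steps most likely to fail:

Step 8 (benzylation of phenol 14, the second half of the protecting-group exchange begun in step 7). The risk is that the phenoxide, which sits para to the benzylic lactone C–O bond, opens the ring to a quinone methide carboxylate before it is benzylated, or that the acid of step 7 erodes the C5 configuration. The fallback sets out from 1 and 6 and comes back to the route at 15, so that steps 7 and 8 are not needed. Benzylation of 1 (BnBr, K2CO3, DMF, 60 °C) gives 4-(benzyloxy)-3-bromo-5-methoxybenzaldehyde F1. A separate Evans aldol addition of boron enolate 7 (made from 6 with Bu2BOTf and iPr2NEt in CH2Cl2) to F1 gives the syn-aldol adduct F2, which lactonises (pyridinium p-toluenesulfonate cat., CH2Cl2) to the lactone imide F3. LiOH/H2O2 cleavage through the peroxy acid F4 gives the lactone acid F5, BH3·SMe2 reduces it to the hydroxymethyl lactone F6, and Dudley benzylation (2-benzyloxy-1-methylpyridinium triflate, MgO, PhCF3, 83 °C) gives 15. The benzyl ether is then carried from the aldehyde, and the free phenol lactone never appears.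

Step 12 (enolate hydroxylation; step 19 is the same reaction in the other series). The risk is incomplete conversion of the fully substituted enolate or weak facial control, because the C5 aryl group lies on the face the oxidant must use. The fallback sets out from 15 and aldehyde 16 and comes back to the route at 22, replacing steps 9–12. Aldol addition of lithium enolate 19 to 16 (LiN(SiMe3)2, THF, −78 °C) gives the β-hydroxy lactone F7 as a mixture of carbinol epimers. Acid-catalysed dehydration (p-toluenesulfonic acid cat., PhMe, 60 °C) gives the (E)-benzylidene lactone F8. Dihydroxylation (OsO4 cat., N-methylmorpholine N-oxide, acetone/H2O) from the face opposite the C4 benzyloxymethyl group gives the diol F9, which already carries the tertiary C3–O bond in the required orientation. Ionic hydrogenation of its para-methoxy-activated secondary benzylic alcohol (Et3SiH, CF3CO2H, CH2Cl2, 0 °C) then gives 22. In this detour the carbinol is made by alkene osmylation instead of enolate oxidation.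

Step 14 (lactol to tetrahydrofuran). The risk is slow formation of the oxocarbenium ion next to the tertiary carbinol, or a 1,2-shift, instead of clean hydride capture. The fallback sets out from 22 and comes back at 24, replacing steps 13–14. LiBH4 (THF, 0 °C → rt) opens the lactone to the triol F10. Acid-catalysed cyclodehydration (CF3SO3H 5 mol%, (CF3)2CHOH/CH2Cl2, 0 °C, stopped at full conversion) re-closes the ring by 5-exo capture of the benzylic cation by the primary alcohol. This O-capture is far faster than attack by the pendant arene and gives the 4,5-trans (5S) tetrahydrofuran 24 as the favoured isomer.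

**Further compounds**

F1 | step 8 | 4-(benzyloxy)-3-bromo-5-methoxybenzaldehyde | O=Cc1cc(OC)c(OCc2ccccc2)c(Br)c1
F2 | step 8 | methyl (3S)-3-{(S)-[4-(benzyloxy)-3-bromo-5-methoxyphenyl](hydroxy)methyl}-4-[(4S)-4-benzyl-2-oxo-1,3-oxazolidin-3-yl]-4-oxobutanoate | COC(=O)C[C@@H]([C@H](O)c1cc(OC)c(OCc2ccccc2)c(Br)c1)C(=O)N1C(=O)OC[C@@H]1Cc1ccccc1
F3 | step 8 | (4S)-4-benzyl-3-{[(2S,3S)-2-[4-(benzyloxy)-3-bromo-5-methoxyphenyl]-5-oxooxolan-3-yl]carbonyl}-1,3-oxazolidin-2-one | C1C(=O)O[C@H](c2cc(OC)c(OCc3ccccc3)c(Br)c2)[C@H]1C(=O)N1C(=O)OC[C@@H]1Cc1ccccc1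
F4 | step 8 | (2S,3S)-2-[4-(benzyloxy)-3-bromo-5-methoxyphenyl]-5-oxooxolane-3-carboperoxoic acid | C1C(=O)O[C@H](c2cc(OC)c(OCc3ccccc3)c(Br)c2)[C@H]1C(=O)OO
F5 | step 8 | (2S,3S)-2-[4-(benzyloxy)-3-bromo-5-methoxyphenyl]-5-oxooxolane-3-carboxylic acid | C1C(=O)O[C@H](c2cc(OC)c(OCc3ccccc3)c(Br)c2)[C@H]1C(=O)O
F6 | step 8 | (4R,5S)-5-[4-(benzyloxy)-3-bromo-5-methoxyphenyl]-4-(hydroxymethyl)oxolan-2-one | C1C(=O)O[C@H](c2cc(OC)c(OCc3ccccc3)c(Br)c2)[C@H]1CO
F7 | step 12 | (4R,5S)-5-[4-(benzyloxy)-3-bromo-5-methoxyphenyl]-3-{[3-(benzyloxy)-4-methoxyphenyl](hydroxy)methyl}-4-[(benzyloxy)methyl]oxolan-2-one (epimers at C3 and at the carbinol carbon) | COc1ccc(C(O)C2C(=O)O[C@H](c3cc(OC)c(OCc4ccccc4)c(Br)c3)[C@H]2COCc2ccccc2)cc1OCc1ccccc1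
F8 | step 12 | (3E,4R,5S)-5-[4-(benzyloxy)-3-bromo-5-methoxyphenyl]-3-[3-(benzyloxy)-4-methoxybenzylidene]-4-[(benzyloxy)methyl]oxolan-2-one | COc1ccc(/C=C2/C(=O)O[C@H](c3cc(OC)c(OCc4ccccc4)c(Br)c3)[C@H]2COCc2ccccc2)cc1OCc1ccccc1
F9 | step 12 | (3R,4R,5S)-5-[4-(benzyloxy)-3-bromo-5-methoxyphenyl]-3-{(S)-[3-(benzyloxy)-4-methoxyphenyl](hydroxy)methyl}-4-[(benzyloxy)methyl]-3-hydroxyoxolan-2-one | COc1ccc([C@H](O)[C@@]2(O)C(=O)O[C@H](c3cc(OC)c(OCc4ccccc4)c(Br)c3)[C@H]2COCc2ccccc2)cc1OCc1ccccc1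
F10 | step 14 | (1S,2R,3S)-1-[4-(benzyloxy)-3-bromo-5-methoxyphenyl]-3-[3-(benzyloxy)-4-methoxybenzyl]-2-[(benzyloxy)methyl]butane-1,3,4-triol | COc1ccc(C[C@@](O)(CO)[C@H](COCc2ccccc2)[C@H](O)c2cc(OC)c(OCc3ccccc3)c(Br)c2)cc1OCc1ccccc1
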